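The readings come from a simulation for an exercise; the scatter is artificial.

Which of oak and ash holds more target at the end of the feed, and how much each holds, had to be said from the three earlier runs.

| setting | Tuesday's | Sunday's | Monday's | oak | ash |
|---|---|---|---|---|---|
| solid substrate | 0.017 M | 0.017 M | 0.017 M | 0.017 M | 0.017 M |
| coupling partner | 0.0425 M (fed, over 3.0 min) | 0.0425 M (fed, over 3.0 min) | 0.0425 M (fed, over 3.0 min) | 0.0425 M (fed, over 3.0 min) | 0.0425 M (fed, over 3.0 min) |
| protic impurity | 0.26 mM | 0.45 mM | 0.51 mM | 0.500 mM | 0.340 mM |
| temperature | 5 °C | 16 °C | 5 °C |  |  |
| remark | run made earlier; the fed solution adds 0.50 times the starting volume | run made earlier; the fed solution adds 0.50 times the starting volume | run made earlier; the fed solution adds 0.50 times the starting volume | at 0 °C throughout; the fed solution adds 0.50 times the starting volume | at 0 °C until 50 s, from then on at 20 °C; the fed solution adds 0.50 times the starting volume |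
| time |  |  |  | 3.0 min | 3.0 min |

- Tuesday's (time / s: target / %): 12.0: 0; 30.0: 1.4; 60.0: 6.3; 90.0: 15.8; 120: 22.0
- Sunday's (time / s: target / %): 12.0: 0; 25.0: 1.7; 40.0: 4.6; 50.0: 7.5
- Monday's (time / s: target / %): 12.0: 0.9; 30.0: 1.7; 60.0: 6.7; 90.0: 14.5; 120: 22.2

(each reading ± 0.5 percentage points)

1. which one finishes higher in amount of target, in percent of the solid substrate charged ("neither" within 2 percentage points) (oak / ash / neither)
2. amount of target at the end, in percent of the solid substrate charged, oak
3. amount of target at the end, in percent of the solid substrate charged, ash

- amounts are per litre of the starting volume; all of the dose is in the solution fed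
- the analysis behind the earlier runs scatters by 0.5 percentage points, standard deviation
- at the start none of the solid substrate is in solution
- what has only dissolved of solid substrate counts as not reacted
- a reading or a percentage of target counts all its forms, free or not

In the runs at 5 °C the target peak first grew with the square of time, y = at², and from about 60.0 s it grew in a straight line of slope s, zero-order to the eye. Integrating a rate 2at that stops rising at s gives y = s(t − L) with L = s/(4a), so I asked what each number was worth in that formula. Counted against the feed rate, the 0.500 mM of oak and the 0.340 mM of ash differ by 0.678 s of feed, and Monday's run, with twice Tuesday's impurity, read 22.2 % against 22.0 % at 120 s, a gap smaller than the scatter, so I dropped the impurity. In my reckoning temperature entered through a, hence through L, while s multiplied the remaining time.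

Pooling Tuesday and Monday, I read s = 0.156 min⁻¹ as a fraction of the charge, and the lag L, the time at which the straight stretch extended backwards meets zero target, as 35.0 s. The margin of 2 percentage points was worth 7.69 s of lag, and in y = s(t − L) a given relative error in s moved the answer 4.14 times as far as the same relative error in L, so s was the number to know best. Sunday's a at 16 °C read 1.62 times that at 5 °C, and its last step read 0.174 min⁻¹ against the 0.156 min⁻¹ of s; I assumed the same s at 0 °C and 20 °C. Scaling a exponentially by 0.0436 K⁻¹ gave oak a lag of 43.5 s and 35.5 %. By this reckoning ash stood at 3.74 % at 50 s, and the warm curve then asked for 0.214 min⁻¹, above s, so I put ash straight onto s with a lag of 35.6 s and 37.5 %. I therefore called ash, though its lead of 2 points sat at the margin.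

The forecast said ash, with 30 % for oak and 50 % for ash, higher on ash than my figure, and noted: “The plateau's temperature dependence is uncertain.”

Oak gave 34.8 % and ash 38.9 %, so ash led by 4.1 points; ash had converted 68.9 % of its solid substrate against 52.0 % in oak, with 30.0 % against 17.2 % standing as side product. Read back through s, these results are lags of 46.3 s for oak and 30.5 s for ash.

    solid substrate ⇌ dissolved substrate, rate k1*(cs1 - [dissolved substrate]) while solid is left; crystals form when [dissolved substrate] > cs1 (solubility = 7.10 mM, k = 0.510 min⁻¹)
    dissolved substrate + coupling partner → target (k = 88.0 M⁻¹ min⁻¹, Ea = 54.0 kJ mol⁻¹)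
    coupling partner → decomposed reagent (k = 0.0170 min⁻¹, Ea = 92.0 kJ mol⁻¹)
    dissolved substrate + target → side product (k = 140 M⁻¹ min⁻¹, Ea = 49.0 kJ mol⁻¹)
    coupling partner + protic impurity → quenched reagent (k = 240 M⁻¹ min⁻¹, Ea = 41.0 kJ mol⁻¹)
    solid product ⇌ target, rate k6*(cs6 - [target]) while solid is left; crystals form when [target] > cs6 (solubility = 6.00 mM, k = 6.40 min⁻¹)
    (constants at 0 °C)

For the neighbour of ash charged with 0.11 M of coupling partner, taking a in proportion to the feed shortened the lag at 0 °C to 16.8 s, with the curve reaching s at 33.6 s, earlier than the change of temperature, and gave 42.4 %. That flask gave 56.6 %, above even s·t = 46.8 %, so its target rose faster on average than s.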